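The trimer is cut at its two C4–C8 bonds into a C4-activated epirobinetinidol, a robinetinidol-type middle unit and (−)-epicatechin. The pyran ring of the flavan units (O1, C2, C3, C4, C4a, C8a) is not cyclised: an α-ketol ring expansion of a 2-aryl-3-hydroxy-2,3-dihydrobenzofuran-3-carbaldehyde, made by enantioselective carbene C–H insertion and enolate hydroxylation, moves C2 from the carbinol carbon to the formyl carbon. One operation enlarges the dihydrofuran to the pyranone, forms C2–C3, sets the trans C3 hydroxyl and leaves the ring A-conjugated C4 carbonyl. The step exploits the C3-hydroxy/C4-benzylic edge of ring C next to 7-oxygenated ring A. The all-cis middle unit follows from 4α-arylation and inversion at C3.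

Key step: step 7

Remark: Rh2(R-PTTL)4 is assumed to give the (2S)-configured cis ester 6 in step 4; if the sense of induction is the opposite, Rh2(S-PTTL)4 is used with no other change.

Step 1
Reactants: 1 1-[4-(benzyloxy)-2-hydroxyphenyl]ethan-1-one; 2 [3,4,5-tris(benzyloxy)phenyl]methanol
Product: 3 1-[4-(benzyloxy)-2-{[3,4,5-tris(benzyloxy)phenyl]methoxy}phenyl]ethan-1-one
Conditions: PPh3, DIAD, THF, 0 °C to rt
Reagents that add atoms: none
Why: Mitsunobu etherification of the acidic, chelated phenol with the activated primary benzylic alcohol; no stereocentre is formed.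

Step 2
Reactants: 3 1-[4-(benzyloxy)-2-{[3,4,5-tris(benzyloxy)phenyl]methoxy}phenyl]ethan-1-one
Product: 4 methyl 2-[4-(benzyloxy)-2-{[3,4,5-tris(benzyloxy)phenyl]methoxy}phenyl]acetate
Conditions: PhI(OAc)2, H2SO4 (cat.), HC(OMe)3, rt
Reagents that add atoms: trimethyl orthoformate, COC(OC)OC
Why: Hypervalent-iodine oxidative 1,2-aryl migration of the enol ether formed in situ (aryl methyl ketone to methyl arylacetate), eased by the electron-rich migrating ring A so that only catalytic acid at room temperature is needed.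

Step 3
Reactants: 4 methyl 2-[4-(benzyloxy)-2-{[3,4,5-tris(benzyloxy)phenyl]methoxy}phenyl]acetate
Product: 5 methyl 2-[4-(benzyloxy)-2-{[3,4,5-tris(benzyloxy)phenyl]methoxy}phenyl]-2-diazoacetate
Conditions: 4-acetamidobenzenesulfonyl azide, DBU, MeCN, 0 °C to rt
Reagents that add atoms: 4-acetamidobenzenesulfonyl azide, CC(=O)Nc1ccc(cc1)S(=O)(=O)N=[N+]=[N-]
Why: Regitz diazo transfer to the benzylic ester enolate should give the donor/acceptor diazo ester.

Step 4
Reactants: 5 methyl 2-[4-(benzyloxy)-2-{[3,4,5-tris(benzyloxy)phenyl]methoxy}phenyl]-2-diazoacetate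
Product: 6 methyl (2S,3R)-6-(benzyloxy)-2-[3,4,5-tris(benzyloxy)phenyl]-2,3-dihydro-1-benzofuran-3-carboxylate (2,3-cis)
Conditions: Rh2(R-PTTL)4 [dirhodium tetrakis(N-phthaloyl-(R)-tert-leucinate)] (1 mol %), toluene, −60 °C
Reagents that add atoms: none
Why: Intramolecular 1,5 C–H insertion of the rhodium carbene into the activated benzylic ether C–H closes the dihydrofuran; the chiral carboxylate ligands set C2 (and the cis C3, which is erased in step 5).

Step 5
Reactants: 6 methyl (2S,3R)-6-(benzyloxy)-2-[3,4,5-tris(benzyloxy)phenyl]-2,3-dihydro-1-benzofuran-3-carboxylate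
Product: 7 methyl (2R,3S)-6-(benzyloxy)-3-hydroxy-2-[3,4,5-tris(benzyloxy)phenyl]-2,3-dihydro-1-benzofuran-3-carboxylate (3-hydroxyl trans to the C2 aryl group)
Conditions: KN(SiMe3)2, THF, −78 °C; then 2-(benzenesulfonyl)-3-phenyloxaziridine, −78 °C; aq. NH4Cl
Reagents that add atoms: 2-(benzenesulfonyl)-3-phenyloxaziridine, O=S(=O)(c1ccccc1)N1OC1c1ccccc1
Why: Davis hydroxylation of the potassium ester enolate, with the oxidant approaching anti to the C2 aryl group; C2 is untouched and its descriptor changes only because C3 gains priority.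

Step 6
Reactants: 7 methyl (2R,3S)-6-(benzyloxy)-3-hydroxy-2-[3,4,5-tris(benzyloxy)phenyl]-2,3-dihydro-1-benzofuran-3-carboxylate
Product: 8 (2R,3S)-6-(benzyloxy)-3-hydroxy-2-[3,4,5-tris(benzyloxy)phenyl]-2,3-dihydro-1-benzofuran-3-carbaldehyde
Conditions: i-Bu2AlH (2.2 equiv), CH2Cl2, −78 °C; aq. KNaC4H4O6 (potassium sodium tartrate)
Reagents that add atoms: none
Why: Partial reduction of the α-hydroxy ester through the chelated aluminium hemiacetal, which should collapse to the aldehyde only on work-up.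

Step 7
Reactants: 8 (2R,3S)-6-(benzyloxy)-3-hydroxy-2-[3,4,5-tris(benzyloxy)phenyl]-2,3-dihydro-1-benzofuran-3-carbaldehyde
Product: 9 (2R,3R)-7-(benzyloxy)-3-hydroxy-2-[3,4,5-tris(benzyloxy)phenyl]-2,3-dihydro-4H-chromen-4-one (2,3-trans)
Conditions: Sc(OTf)3 (10 mol %), CH2Cl2, 0 °C to rt
Reagents that add atoms: none
Why: Sc(OTf)3 chelates the hydroxyl and formyl oxygens of 8 in a five-membered ring, and the C3–C2 bond, held nearly perpendicular to the carbonyl plane, shifts suprafacially to the formyl carbon while the carbinol carbon becomes the C4 ketone. The closest known reaction type is the α-ketol (acyloin) rearrangement of tertiary α-hydroxy aldehydes, long used for one-carbon ring enlargement of 1-hydroxycycloalkyl carbonyl compounds such as D-homoannulation. No ring is closed by cyclisation: the five-membered ring O1–C2–C3–C3a–C7a grows to the six-membered ring O1–C2–C3–C4–C4a–C8a by a 1,2-shift through a three-centre transition state that inserts the former formyl carbon between C2 and the carbinol carbon. C2 migrates with retention and keeps the configuration set in step 4, and the new C3 centre is fixed by the syn chelate, which places its hydroxyl trans to the C2 aryl group, the diequatorial arrangement that equilibration next to the ketone would also give. The step needs C2 to migrate in preference to the ring A carbon, which its oxygen substituent, its benzylic character and the gain of the ring A-conjugated ketone should secure; should the aryl carbon shift instead, the 4-hydroxy-3-ketone formed is still ring-expanded and can tautomerise through the enediol to 9. Relief of five-ring strain and the change from aldehyde to aryl ketone drive the step forward.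

Step 8
Reactants: 9 (2R,3R)-7-(benzyloxy)-3-hydroxy-2-[3,4,5-tris(benzyloxy)phenyl]-2,3-dihydro-4H-chromen-4-one
Product: 11 (2R,3S)-7-(benzyloxy)-2-[3,4,5-tris(benzyloxy)phenyl]chroman-3-ol (tetra-O-benzylrobinetinidol), via 3,4-diol 10 (not isolated)
Conditions: NaBH4, THF–MeOH, 0 °C; crude diol, then Et3SiH, CF3CO2H, CH2Cl2, −20 to 0 °C
Reagents that add atoms: none
Why: Hydride reduction of the aryl ketone followed by ionic hydrogenation (silane capture of the para-alkoxy-stabilised C4 cation) should remove the C4 oxygen without touching C2 or C3.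

Step 9
Reactants: 11 (2R,3S)-7-(benzyloxy)-2-[3,4,5-tris(benzyloxy)phenyl]chroman-3-ol
Product: 12 (2R,3S)-7-(benzyloxy)-6-bromo-2-[3,4,5-tris(benzyloxy)phenyl]chroman-3-ol
Conditions: NBS, CH2Cl2, −20 °C
Reagents that add atoms: N-bromosuccinimide, BrN1C(=O)CCC1=O
Why: Electrophilic aromatic bromination at C6, para to O1 and ortho to the 7-benzyloxy group and the least hindered activated position, which blocks C6 so that C8 is the only free activated site of ring A.

Step 10
Reactants: 12 (2R,3S)-7-(benzyloxy)-6-bromo-2-[3,4,5-tris(benzyloxy)phenyl]chroman-3-ol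
Product: 13 (2R)-7-(benzyloxy)-6-bromo-2-[3,4,5-tris(benzyloxy)phenyl]chroman-3-one
Conditions: Dess–Martin periodinane, CH2Cl2, rt
Reagents that add atoms: none
Why: Dess–Martin oxidation of the secondary alcohol under near-neutral conditions, which should keep the α-stereocentre C2 intact.

Step 11
Reactants: 13 (2R)-7-(benzyloxy)-6-bromo-2-[3,4,5-tris(benzyloxy)phenyl]chroman-3-one
Product: 14 (2R,3R)-7-(benzyloxy)-6-bromo-2-[3,4,5-tris(benzyloxy)phenyl]chroman-3-ol (2,3-cis)
Conditions: LiBH(s-Bu)3 (L-Selectride), THF, −78 °C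
Reagents that add atoms: none
Why: The bulky hydride attacks the flavan-3-one from the face anti to the C2 aryl group and should give the axial 3-hydroxyl cis to it (the established catechin-to-epicatechin inversion).

Step 12
Reactants: 14 (2R,3R)-7-(benzyloxy)-6-bromo-2-[3,4,5-tris(benzyloxy)phenyl]chroman-3-ol
Product: 15 (2R,3R)-3,7-bis(benzyloxy)-6-bromo-2-[3,4,5-tris(benzyloxy)phenyl]chromane
Conditions: NaH, BnBr, Bu4NI (cat.), DMF, 0 °C to rt
Reagents that add atoms: benzyl bromide, BrCc1ccccc1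
Why: Williamson etherification protects the C3 hydroxyl of the future upper unit against the later oxidation.

Step 13
Reactants: 15 (2R,3R)-3,7-bis(benzyloxy)-6-bromo-2-[3,4,5-tris(benzyloxy)phenyl]chromane
Product: 16 (2R,3R,4S)-3,7-bis(benzyloxy)-6-bromo-4-(2-ethoxyethoxy)-2-[3,4,5-tris(benzyloxy)phenyl]chromane (4β)
Conditions: DDQ, HOCH2CH2OEt, CH2Cl2, rt
Reagents that add atoms: 2-ethoxyethanol, CCOCCO
Why: DDQ abstracts hydride from C4 (para to the 7-alkoxy group, ortho to O1) and the alcohol should trap the cation trans to the 3-benzyloxy group.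

Step 14
Reactants: 16 (2R,3R,4S)-3,7-bis(benzyloxy)-6-bromo-4-(2-ethoxyethoxy)-2-[3,4,5-tris(benzyloxy)phenyl]chromane; 12 (2R,3S)-7-(benzyloxy)-6-bromo-2-[3,4,5-tris(benzyloxy)phenyl]chroman-3-ol
Product: 17 dimer penta-O-benzyl-6-bromoepirobinetinidol-(4β→8)-tetra-O-benzyl-6-bromorobinetinidol [upper unit (2R,3R,4R); lower unit (2R,3S)]
Conditions: TMSOTf (cat.), nucleophile in fourfold excess, CH2Cl2, −78 to −30 °C; Et3N quench
Reagents that add atoms: none
Why: Lewis-acid Friedel–Crafts coupling of the flavan-4-yl cation, attacked anti to the 3-benzyloxy group (4β) by C8 of 12, whose C6 is blocked and which is used in excess to suppress self-condensation.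

Step 15
Reactants: 17 dimer penta-O-benzyl-6-bromoepirobinetinidol-(4β→8)-tetra-O-benzyl-6-bromorobinetinidol
Product: 18 the same dimer carrying a 4β-(2-ethoxyethoxy) group on its lower unit [lower unit (2R,3S,4S)]
Conditions: DDQ, HOCH2CH2OEt, CH2Cl2, rt
Reagents that add atoms: 2-ethoxyethanol, CCOCCO
Why: DDQ benzylic oxidation at the C4 methylene of the lower unit with trapping by the alcohol on the face anti to the C2 aryl group, the tertiary C4–H of the upper unit being shielded by its two aryl groups.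

Step 16
Reactants: 19 (−)-epicatechin
Product: 20 (2R,3R)-5,7-bis(benzyloxy)-2-[3,4-bis(benzyloxy)phenyl]chroman-3-ol (tetra-O-benzylepicatechin)
Conditions: BnBr, K2CO3, DMF, rt, argon
Reagents that add atoms: benzyl bromide, BrCc1ccccc1
Why: Williamson alkylation of the four phenols only, since carbonate does not deprotonate the secondary alcohol.

Step 17
Reactants: 18 dimer with the 4β-(2-ethoxyethoxy) group on its lower unit; 20 tetra-O-benzylepicatechin
Product: 21 protected trimer with a 2,3-trans-3,4-trans middle unit (2R,3S,4S) bearing a free 3-hydroxyl and joined (4α→8) to tetra-O-benzylepicatechin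
Conditions: TMSOTf (cat.), nucleophile in fourfold excess, CH2Cl2, −78 to −40 °C; Et3N quench
Reagents that add atoms: none
Why: Friedel–Crafts coupling in which C8 of the phloroglucinol-type ring of 20 attacks the 2,3-trans flavan-4-yl cation anti to its 3-hydroxyl, which should give the 3,4-trans (4α) bond with the C2 and C4 aryl groups cis.

Step 18
Reactants: 21 protected trimer with free 3-hydroxyls in the middle and lower units
Product: 22 protected trimer with C3 ketones in the middle unit (2R,4S) and in the epicatechin unit (2R)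
Conditions: Dess–Martin periodinane (excess), NaHCO3, CH2Cl2, rt
Reagents that add atoms: none
Why: Dess–Martin oxidation of the two free secondary alcohols, while the upper unit is protected as its 3-benzyl ether.

Step 19
Reactants: 22 protected trimer with C3 ketones in the middle and lower units
Product: 23 protected trimer with the all-cis middle unit (2R,3R,4S) and the 2,3-cis lower unit (2R,3R)
Conditions: LiBH(s-Bu)3 (L-Selectride, excess), THF, −78 °C
Reagents that add atoms: none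
Why: The bulky hydride adds to each flavan-3-one from the face anti to the C2 aryl group (in the middle unit also anti to the cis C4 aryl group), which should give axial 3-hydroxyls: the all-cis middle unit and the restored epicatechin configuration.

Step 20
Reactants: 23 protected trimer carrying thirteen benzyl ethers and two aryl bromides
Product: 24 epirobinetinidol-(4β→8)-epirobinetinidol-(4α→8)-epicatechin (the target) [upper (2R,3R,4R); middle (2R,3R,4S); lower (2R,3R)]
Conditions: H2 (1 atm), Pd(OH)2/C, NaOAc, THF–MeOH–H2O, rt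
Reagents that add atoms: none
Why: Hydrogenolysis should cleave all thirteen benzyl ethers and both aryl C–Br bonds in one operation, with acetate buffering the HBr so that the interflavan bonds are not cleaved.

Compound list
1 | 1-[4-(benzyloxy)-2-hydroxyphenyl]ethan-1-one | CC(=O)c1ccc(OCc2ccccc2)cc1O | starting material
2 | [3,4,5-tris(benzyloxy)phenyl]methanol | OCc1cc(OCc2ccccc2)c(OCc2ccccc2)c(OCc2ccccc2)c1 | starting material
3 | 1-[4-(benzyloxy)-2-{[3,4,5-tris(benzyloxy)phenyl]methoxy}phenyl]ethan-1-one | CC(=O)c1ccc(OCc2ccccc2)cc1OCc1cc(OCc2ccccc2)c(OCc2ccccc2)c(OCc2ccccc2)c1 | intermediate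
4 | methyl 2-[4-(benzyloxy)-2-{[3,4,5-tris(benzyloxy)phenyl]methoxy}phenyl]acetate | COC(=O)Cc1ccc(OCc2ccccc2)cc1OCc1cc(OCc2ccccc2)c(OCc2ccccc2)c(OCc2ccccc2)c1 | intermediate
5 | methyl 2-[4-(benzyloxy)-2-{[3,4,5-tris(benzyloxy)phenyl]methoxy}phenyl]-2-diazoacetate | COC(=O)C(=[N+]=[N-])c1ccc(OCc2ccccc2)cc1OCc1cc(OCc2ccccc2)c(OCc2ccccc2)c(OCc2ccccc2)c1 | intermediate
6 | methyl (2S,3R)-6-(benzyloxy)-2-[3,4,5-tris(benzyloxy)phenyl]-2,3-dihydro-1-benzofuran-3-carboxylate (cis) | O(Cc1ccccc1)c1ccc2c(c1)O[C@H](c1cc(OCc3ccccc3)c(OCc3ccccc3)c(OCc3ccccc3)c1)[C@@H]2C(=O)OC | intermediate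
7 | methyl (2R,3S)-6-(benzyloxy)-3-hydroxy-2-[3,4,5-tris(benzyloxy)phenyl]-2,3-dihydro-1-benzofuran-3-carboxylate | O(Cc1ccccc1)c1ccc2c(c1)O[C@H](c1cc(OCc3ccccc3)c(OCc3ccccc3)c(OCc3ccccc3)c1)[C@]2(O)C(=O)OC | intermediate
8 | (2R,3S)-6-(benzyloxy)-3-hydroxy-2-[3,4,5-tris(benzyloxy)phenyl]-2,3-dihydro-1-benzofuran-3-carbaldehyde | O(Cc1ccccc1)c1ccc2c(c1)O[C@H](c1cc(OCc3ccccc3)c(OCc3ccccc3)c(OCc3ccccc3)c1)[C@]2(O)C=O | intermediate
9 | (2R,3R)-7-(benzyloxy)-3-hydroxy-2-[3,4,5-tris(benzyloxy)phenyl]-2,3-dihydro-4H-chromen-4-one | O(Cc1ccccc1)c1ccc2c(c1)O[C@H](c1cc(OCc3ccccc3)c(OCc3ccccc3)c(OCc3ccccc3)c1)[C@@H](O)C2=O | intermediate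
10 | (2R,3S,4R)-7-(benzyloxy)-2-[3,4,5-tris(benzyloxy)phenyl]chromane-3,4-diol | O(Cc1ccccc1)c1ccc2c(c1)O[C@H](c1cc(OCc3ccccc3)c(OCc3ccccc3)c(OCc3ccccc3)c1)[C@@H](O)[C@@H]2O | intermediate
11 | (2R,3S)-7-(benzyloxy)-2-[3,4,5-tris(benzyloxy)phenyl]chroman-3-ol | O(Cc1ccccc1)c1ccc2c(c1)O[C@H](c1cc(OCc3ccccc3)c(OCc3ccccc3)c(OCc3ccccc3)c1)[C@@H](O)C2 | intermediate
12 | (2R,3S)-7-(benzyloxy)-6-bromo-2-[3,4,5-tris(benzyloxy)phenyl]chroman-3-ol | O(Cc1ccccc1)c1c(Br)cc2c(c1)O[C@H](c1cc(OCc3ccccc3)c(OCc3ccccc3)c(OCc3ccccc3)c1)[C@@H](O)C2 | intermediate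
13 | (2R)-7-(benzyloxy)-6-bromo-2-[3,4,5-tris(benzyloxy)phenyl]chroman-3-one | O(Cc1ccccc1)c1c(Br)cc2c(c1)O[C@H](c1cc(OCc3ccccc3)c(OCc3ccccc3)c(OCc3ccccc3)c1)C(=O)C2 | intermediate
14 | (2R,3R)-7-(benzyloxy)-6-bromo-2-[3,4,5-tris(benzyloxy)phenyl]chroman-3-ol | O(Cc1ccccc1)c1c(Br)cc2c(c1)O[C@H](c1cc(OCc3ccccc3)c(OCc3ccccc3)c(OCc3ccccc3)c1)[C@H](O)C2 | intermediate
15 | (2R,3R)-3,7-bis(benzyloxy)-6-bromo-2-[3,4,5-tris(benzyloxy)phenyl]chromane | O(Cc1ccccc1)c1c(Br)cc2c(c1)O[C@H](c1cc(OCc3ccccc3)c(OCc3ccccc3)c(OCc3ccccc3)c1)[C@H](OCc1ccccc1)C2 | intermediate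
16 | (2R,3R,4S)-3,7-bis(benzyloxy)-6-bromo-4-(2-ethoxyethoxy)-2-[3,4,5-tris(benzyloxy)phenyl]chromane | O(Cc1ccccc1)c1c(Br)cc2c(c1)O[C@H](c1cc(OCc3ccccc3)c(OCc3ccccc3)c(OCc3ccccc3)c1)[C@H](OCc1ccccc1)[C@H]2OCCOCC | intermediate
17 | penta-O-benzyl-6-bromoepirobinetinidol-(4β→8)-tetra-O-benzyl-6-bromorobinetinidol, upper (2R,3R,4R), lower (2R,3S) | O(Cc1ccccc1)c1c(Br)cc2c(c1)O[C@H](c1cc(OCc3ccccc3)c(OCc3ccccc3)c(OCc3ccccc3)c1)[C@H](OCc1ccccc1)[C@H]2c1c(OCc2ccccc2)c(Br)cc2c1O[C@H](c1cc(OCc3ccccc3)c(OCc3ccccc3)c(OCc3ccccc3)c1)[C@@H](O)C2 | intermediate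
18 | the dimer of step 14 with a 4β-(2-ethoxyethoxy) group on the lower unit, lower (2R,3S,4S) | O(Cc1ccccc1)c1c(Br)cc2c(c1)O[C@H](c1cc(OCc3ccccc3)c(OCc3ccccc3)c(OCc3ccccc3)c1)[C@H](OCc1ccccc1)[C@H]2c1c(OCc2ccccc2)c(Br)cc2c1O[C@H](c1cc(OCc3ccccc3)c(OCc3ccccc3)c(OCc3ccccc3)c1)[C@@H](O)[C@H]2OCCOCC | intermediate
19 | (−)-epicatechin, (2R,3R)-2-(3,4-dihydroxyphenyl)chromane-3,5,7-triol | Oc1cc(O)c2c(c1)O[C@H](c1ccc(O)c(O)c1)[C@H](O)C2 | starting material
20 | (2R,3R)-5,7-bis(benzyloxy)-2-[3,4-bis(benzyloxy)phenyl]chroman-3-ol | O(Cc1ccccc1)c1cc(OCc3ccccc3)c2c(c1)O[C@H](c1ccc(OCc3ccccc3)c(OCc3ccccc3)c1)[C@H](O)C2 | intermediate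
21 | protected trimer, middle unit (2R,3S,4S) 2,3-trans-3,4-trans with free 3-hydroxyl, (4α→8) to tetra-O-benzylepicatechin | O(Cc1ccccc1)c1c(Br)cc2c(c1)O[C@H](c1cc(OCc3ccccc3)c(OCc3ccccc3)c(OCc3ccccc3)c1)[C@H](OCc1ccccc1)[C@H]2c1c(OCc2ccccc2)c(Br)cc2c1O[C@H](c1cc(OCc3ccccc3)c(OCc3ccccc3)c(OCc3ccccc3)c1)[C@@H](O)[C@@H]2c1c(OCc2ccccc2)cc(OCc2ccccc2)c2c1O[C@H](c1ccc(OCc3ccccc3)c(OCc3ccccc3)c1)[C@H](O)C2 | intermediate
22 | protected trimer with C3 ketones in the middle and lower units | O(Cc1ccccc1)c1c(Br)cc2c(c1)O[C@H](c1cc(OCc3ccccc3)c(OCc3ccccc3)c(OCc3ccccc3)c1)[C@H](OCc1ccccc1)[C@H]2c1c(OCc2ccccc2)c(Br)cc2c1O[C@H](c1cc(OCc3ccccc3)c(OCc3ccccc3)c(OCc3ccccc3)c1)C(=O)[C@@H]2c1c(OCc2ccccc2)cc(OCc2ccccc2)c2c1O[C@H](c1ccc(OCc3ccccc3)c(OCc3ccccc3)c1)C(=O)C2 | intermediate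
23 | protected trimer, middle unit (2R,3R,4S) all-cis, lower unit (2R,3R) | O(Cc1ccccc1)c1c(Br)cc2c(c1)O[C@H](c1cc(OCc3ccccc3)c(OCc3ccccc3)c(OCc3ccccc3)c1)[C@H](OCc1ccccc1)[C@H]2c1c(OCc2ccccc2)c(Br)cc2c1O[C@H](c1cc(OCc3ccccc3)c(OCc3ccccc3)c(OCc3ccccc3)c1)[C@H](O)[C@@H]2c1c(OCc2ccccc2)cc(OCc2ccccc2)c2c1O[C@H](c1ccc(OCc3ccccc3)c(OCc3ccccc3)c1)[C@H](O)C2 | intermediate
24 | epirobinetinidol-(4β→8)-epirobinetinidol-(4α→8)-epicatechin | Oc1ccc2c(c1)O[C@H](c1cc(O)c(O)c(O)c1)[C@H](O)[C@H]2c1c(O)ccc2c1O[C@H](c1cc(O)c(O)c(O)c1)[C@H](O)[C@@H]2c1c(O)cc(O)c2c1O[C@H](c1ccc(O)c(O)c1)[C@H](O)C2 | target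

Total step count: 20. Longest linear sequence: 19 steps (steps 1 to 15, then 17 to 20; step 16 is a side branch).

Steps most likely to fail

Step 14. The flavan-4-yl cation may not find the doubly flanked, bromine-deactivated C8 of 12 fast enough, so that attack on the pyrogallol rings or self-condensation of the electrophile takes over. The fallback sets out from 11 and 16 and comes back at 17, replacing the blocking-group logic by a boron nucleophile placed at C8. Compound 11 is treated with n-BuLi (2.2 equiv) and TMEDA in THF (−78 to 0 °C, kept cold to outrun metalation of the benzyl ethers), which forms the alkoxide and then lithiates C8 between O1 and the 7-benzyloxy group. Quenching with B(OMe)3 and aqueous KHF2 gives the potassium C8-trifluoroborate of tetra-O-benzylrobinetinidol F1. F1 and 16 are joined with BF3·OEt2 in CH2Cl2–MeCN by ipso-substitution of the aryltrifluoroborate by the flavan-4-yl cation, again anti to the 3-benzyloxy group, to give the dimer without bromine on the lower unit F2. NBS should then brominate C6 of the lower unit (para to O1) and give 17.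

Step 19. Hydride delivery to the flanked middle-unit ketone may be slow, so that enolisation toward the doubly benzylic C4, epimerisation at C2 or C4, or loss of facial selectivity competes. The fallback sets out from 14, 16 and 20 and comes back at 23, building the all-cis middle unit by aryllithium addition and ionic reduction instead of ketone reduction. The 2,3-cis alcohol 14 (excess) is coupled with 16 under TMSOTf as in step 14 to give the dimer with a 2,3-cis lower unit F3. DDQ in wet CH2Cl2 gives the lower-unit 3,4-diol F4, and MnO2 oxidises only its benzylic C4 hydroxyl to the 3-hydroxy-4-ketone F5. Separately, 20 is brominated at C8 with NBS to 8-bromo-tetra-O-benzylepicatechin F6. F6 is turned into the alkoxide aryllithium with n-BuLi then t-BuLi (THF, −78 °C) and added in excess to F5, one equivalent serving to deprotonate its 3-hydroxyl, to give the tertiary benzylic carbinol F7. Ionic reduction (Et3SiH or Bu3SnH, CF3CO2H, CH2Cl2) should deliver hydride to the C4 cation anti to the C3 oxygen and the C2 aryl group, which places the epicatechin unit cis to both and gives 23.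

Step 7. Migration of the ring A carbon may compete with that of C2, and the transient 3-oxo isomer or a Lewis-acid ring opening may erode the configuration at C2.

Further compounds
F1 | step 14 | potassium {(2R,3S)-7-(benzyloxy)-3-hydroxy-2-[3,4,5-tris(benzyloxy)phenyl]chroman-8-yl}trifluoroborate | [K+].F[B-](F)(F)c1c(OCc2ccccc2)ccc2c1O[C@H](c1cc(OCc3ccccc3)c(OCc3ccccc3)c(OCc3ccccc3)c1)[C@@H](O)C2
F2 | step 14 | penta-O-benzyl-6-bromoepirobinetinidol-(4β→8)-tetra-O-benzylrobinetinidol (no bromine on the lower unit) | O(Cc1ccccc1)c1c(Br)cc2c(c1)O[C@H](c1cc(OCc3ccccc3)c(OCc3ccccc3)c(OCc3ccccc3)c1)[C@H](OCc1ccccc1)[C@H]2c1c(OCc2ccccc2)ccc2c1O[C@H](c1cc(OCc3ccccc3)c(OCc3ccccc3)c(OCc3ccccc3)c1)[C@@H](O)C2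
F3 | step 19 | penta-O-benzyl-6-bromoepirobinetinidol-(4β→8)-tetra-O-benzyl-6-bromoepirobinetinidol (lower unit 2,3-cis) | O(Cc1ccccc1)c1c(Br)cc2c(c1)O[C@H](c1cc(OCc3ccccc3)c(OCc3ccccc3)c(OCc3ccccc3)c1)[C@H](OCc1ccccc1)[C@H]2c1c(OCc2ccccc2)c(Br)cc2c1O[C@H](c1cc(OCc3ccccc3)c(OCc3ccccc3)c(OCc3ccccc3)c1)[C@H](O)C2
F4 | step 19 | dimer F3 with a 4β-hydroxyl on the lower unit (3,4-diol) | O(Cc1ccccc1)c1c(Br)cc2c(c1)O[C@H](c1cc(OCc3ccccc3)c(OCc3ccccc3)c(OCc3ccccc3)c1)[C@H](OCc1ccccc1)[C@H]2c1c(OCc2ccccc2)c(Br)cc2c1O[C@H](c1cc(OCc3ccccc3)c(OCc3ccccc3)c(OCc3ccccc3)c1)[C@H](O)[C@H]2O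
F5 | step 19 | dimer with 2,3-cis 3-hydroxy-4-ketone lower unit | O(Cc1ccccc1)c1c(Br)cc2c(c1)O[C@H](c1cc(OCc3ccccc3)c(OCc3ccccc3)c(OCc3ccccc3)c1)[C@H](OCc1ccccc1)[C@H]2c1c(OCc2ccccc2)c(Br)cc2c1O[C@H](c1cc(OCc3ccccc3)c(OCc3ccccc3)c(OCc3ccccc3)c1)[C@H](O)C2=O
F6 | step 19 | (2R,3R)-5,7-bis(benzyloxy)-2-[3,4-bis(benzyloxy)phenyl]-8-bromochroman-3-ol | Brc1c(OCc2ccccc2)cc(OCc2ccccc2)c2c1O[C@H](c1ccc(OCc3ccccc3)c(OCc3ccccc3)c1)[C@H](O)C2
F7 | step 19 | trimer with tertiary C4 carbinol in the middle unit (4α-hydroxyl, 4β-aryl) | O(Cc1ccccc1)c1c(Br)cc2c(c1)O[C@H](c1cc(OCc3ccccc3)c(OCc3ccccc3)c(OCc3ccccc3)c1)[C@H](OCc1ccccc1)[C@H]2c1c(OCc2ccccc2)c(Br)cc2c1O[C@H](c1cc(OCc3ccccc3)c(OCc3ccccc3)c(OCc3ccccc3)c1)[C@H](O)[C@@]2(O)c1c(OCc2ccccc2)cc(OCc2ccccc2)c2c1O[C@H](c1ccc(OCc3ccccc3)c(OCc3ccccc3)c1)[C@H](O)C2
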